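**Plan**

1. Numbering is that of eremophilane: decalin C1–C10, C14 on C5, C15 on C4, isopropenyl C11–C13 on C7. β is the face of C14 and of the C7 isopropenyl group. The target is the 2α,8α-diol 9α-ester with 4β,5β-dimethyl, 7β-isopropenyl and 10αH (trans-decalin).
2. Cuts: the ester C–O at O9; ring A at C3–C4 (C4–H then comes from reduction of a C3=C4 enone); C10–C1 (enolate allylation) and C5–C4 (vinyl 1,4-addition) on a ring-B enone; O8 (α′-hydroxylation); ring B itself from (+)-3-carene.
3. Forward: carene → ring-B enone 4 → O8, C5 (vinyl/methyl), C10 (allyl) and O9 on the monocycle → ring A closed at C3–C4 → enone reduction → ester at O9 → C2 reduction → desilylation.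
4. Stereochemistry: C7 comes from carene. C8, C5, C10 and C9 are relayed from C7 on the monocyclic chair (anti hydroxylation, 3,5-trans conjugate addition, anti allylation, equatorial hydride attack). C4 comes from axial protonation anti to C14, and C2 from equatorial attack of a bulky hydride.
5. Enabling feature: C2 of ring A is oxygenated and C4 carries a methyl next to the quaternary C5. A C2 methyl ketone (nucleophilic C3) and a vinyl group on C5 (C4=C15) therefore form a 2-silyloxy-1,6-diene. A 6-exo insertion joins C3 to C4 and turns the vinyl CH2 into the C15 methyl.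

Key step: step 9

**Route**

Step 1
Reactants: 1 (+)-3-carene
Product: 2 car-3-en-5-one [(1R,6S)-4,7,7-trimethylbicyclo[4.1.0]hept-3-en-2-one]
Conditions: CrO3 (5 mol%), t-BuOOH (70% aq.), CH2Cl2, 25 °C
Reagents that add atoms: tert-butyl hydroperoxide, CC(C)(C)OO
Why: Chromium-catalysed allylic oxidation attacks the ring CH2 next to the unsubstituted alkene carbon, which should give the β-methyl enone conjugated to the cyclopropane without touching either stereocentre.

Step 2
Reactants: 2 car-3-en-5-one
Product: 4 (S)-3-methyl-5-(prop-1-en-2-yl)cyclohex-2-en-1-one, via tertiary bromide 3 (not isolated)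
Conditions: HBr (33% in AcOH), CH2Cl2, 0 °C; evaporate; then DBU, toluene, 60 °C
Reagents that add atoms: none
Why: Acid-mediated homo-conjugate opening of the cyclopropyl ketone should cleave the exocyclic cyclopropane bond that overlaps with the carbonyl π system and releases the tertiary carbon (as in the carone to hydrobromide opening), and E2 dehydrobromination at a methyl hydrogen then gives the isopropenyl group; the carane C1 stereocentre is not involved and becomes C7.

Step 3
Reactants: 4 (S)-3-methyl-5-(prop-1-en-2-yl)cyclohex-2-en-1-one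
Product: 6 (5R,6R)-6-hydroxy-3-methyl-5-(prop-1-en-2-yl)cyclohex-2-en-1-one, via lithium dienolate 5 (not isolated)
Conditions: LiN(i-Pr)2, THF, −78 °C; then 2-(phenylsulfonyl)-3-phenyloxaziridine, −78 °C; then H2O
Reagents that add atoms: 2-(phenylsulfonyl)-3-phenyloxaziridine, O=S(=O)(N1OC1c1ccccc1)c1ccccc1
Why: Kinetic α′-deprotonation gives the cross-conjugated dienolate, and Davis oxaziridine hydroxylation should occur anti to the adjacent isopropenyl group, setting O8 trans to it (8α), as in α′-functionalisation of carvone-type enolates.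

Step 4
Reactants: 6 (5R,6R)-6-hydroxy-3-methyl-5-(prop-1-en-2-yl)cyclohex-2-en-1-one
Product: 7 (5R,6R)-6-(tert-butyldimethylsilyloxy)-3-methyl-5-(prop-1-en-2-yl)cyclohex-2-en-1-one
Conditions: t-BuMe2SiCl, imidazole, DMF, 25 °C
Reagents that add atoms: tert-butyldimethylsilyl chloride, CC(C)(C)[Si](C)(C)Cl
Why: Standard silylation of a secondary alcohol protects O8 for the organometallic, oxidative and reductive steps that follow.

Step 5
Reactants: 7 (5R,6R)-6-(tert-butyldimethylsilyloxy)-3-methyl-5-(prop-1-en-2-yl)cyclohex-2-en-1-one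
Product: 10 (2R,3R,5R,6R)-2-allyl-6-(tert-butyldimethylsilyloxy)-3-methyl-5-(prop-1-en-2-yl)-3-vinylcyclohexan-1-one, via trimethylsilyl enol ether 8 (not isolated), via lithium enolate 9 (not isolated)
Conditions: CH2=CHMgBr, CuBr·SMe2 (10 mol%), Me3SiCl, THF, −78 °C; then MeLi, THF, 0 °C; then CH2=CHCH2Br, DMPU, −78 → 0 °C
Reagents that add atoms: vinylmagnesium bromide, C=C[Mg]Br; allyl bromide, C=CCBr
Why: Copper-catalysed, Me3SiCl-accelerated 1,4-addition should deliver the vinyl group axially and trans to the equatorial C7 isopropenyl group (3,5-trans rule), making C5 quaternary with vinyl α and methyl β, and the regiospecific lithium enolate is then allylated at C10 anti to the pseudo-axial vinyl group (10β-allyl, trans to the vinyl group).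

Step 6
Reactants: 10 (2R,3R,5R,6R)-2-allyl-6-(tert-butyldimethylsilyloxy)-3-methyl-5-(prop-1-en-2-yl)-3-vinylcyclohexan-1-one
Product: 11 (1S,2R,3R,5R,6R)-2-allyl-6-(tert-butyldimethylsilyloxy)-3-methyl-5-(prop-1-en-2-yl)-3-vinylcyclohexan-1-ol
Conditions: LiBH(s-Bu)3 (L-Selectride), THF, −78 °C; then H2O
Reagents that add atoms: none
Why: The bulky hydride should attack C9 along the equatorial trajectory, away from the syn-axial C5 vinyl group of the reacting chair, so the new hydroxyl is axial and cis to the equatorial 8α-silyloxy group (9α), the usual outcome with 2-alkoxycyclohexanones.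

Step 7
Reactants: 11 (1S,2R,3R,5R,6R)-2-allyl-6-(tert-butyldimethylsilyloxy)-3-methyl-5-(prop-1-en-2-yl)-3-vinylcyclohexan-1-ol
Product: 12 9-O-triethylsilyl ether of 11 (10β-allyl, 5β-methyl, 5α-vinyl, 7β-isopropenyl, 8α-OSiMe2t-Bu, 9α-OSiEt3)
Conditions: Et3SiOSO2CF3, 2,6-lutidine, CH2Cl2, −78 → 0 °C
Reagents that add atoms: triethylsilyl trifluoromethanesulfonate, CC[Si](CC)(CC)OS(=O)(=O)C(F)(F)F
Why: Silyl triflate silylation of the hindered 9α-hydroxyl installs a group that is more acid-labile than the O8 silyl ether, so the two oxygens stay distinguishable.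

Step 8
Reactants: 12 9-O-triethylsilyl ether of 11
Product: 13 methyl ketone (10β-CH2C(=O)CH3, 5β-methyl, 5α-vinyl, 7β-isopropenyl, 8α-OSiMe2t-Bu, 9α-OSiEt3)
Conditions: PdCl2 (10 mol%), Cu(OAc)2 (20 mol%), O2 (1 atm), DMA/H2O (7:1), 25 °C
Reagents that add atoms: water, O
Why: Tsuji–Wacker oxidation is sensitive to steric hindrance, so the unhindered allyl terminus should be oxidised to the methyl ketone while the neopentyl vinyl group on C5 and the 1,1-disubstituted isopropenyl group remain.

Step 9
Reactants: 13 methyl ketone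
Product: 15 8α-(tert-butyldimethylsilyloxy)-9α-(triethylsilyloxy)-10αH-eremophila-3,11-dien-2-one, via trimethylsilyl enol ether 14 (not isolated)
Conditions: LiN(i-Pr)2, Me3SiCl, THF, −78 °C; evaporate; then Pd(OAc)2 (1.1 equiv), MeCN, 25 → 40 °C
Reagents that add atoms: none
Why: Kinetic deprotonation at the methyl terminus (C3) and O-silylation give the 2-silyloxy-1,6-diene 14; transmetalation to divalent palladium forms the C3-bound palladium enolate, which adds syn across the C5 vinyl group so that C3 bonds to C4 and palladium sits on C15, and β-hydride elimination followed by re-addition and elimination of the palladium hydride moves the double bond into conjugation, leaving C15 as the methyl group of a 3-methylcyclohex-2-enone. The closest known reaction type is the Ito–Saegusa cyclisation of silyl enol ethers of alkenyl methyl ketones to 3-methylcyclohex-2-enones. Ring A (C1, C2, C3, C4, C5, C10) closes in the 6-exo-trig mode. No new stereocentre survives, because C4 ends sp2: both faces of the vinyl group converge on the same enone and C4 is set in step 10, while the trans ring fusion is carried over from the trans C10/C5 substituents of 13, both equatorial in the reacting chair. The step needs 6-exo insertion in preference to 7-endo insertion or plain loss of the silyl group; the six-atom tether and the absence of β-hydrogens on the C3 palladium enolate favour insertion, the isopropenyl group on C7 cannot reach the enolate, and the syn-axial clash between the 9α-silyloxy and C5 vinyl groups in the other chair pushes ring B towards the reactive conformer.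

Step 10
Reactants: 15 8α-(tert-butyldimethylsilyloxy)-9α-(triethylsilyloxy)-10αH-eremophila-3,11-dien-2-one
Product: 16 8α-(tert-butyldimethylsilyloxy)-9α-(triethylsilyloxy)-4αH,10αH-eremophil-11-en-2-one
Conditions: Li, NH3 (l)/THF, −78 °C; then NH4Cl
Reagents that add atoms: none
Why: Dissolving-metal reduction of the enone should protonate the β-carbon C4 axially on the α face, anti to the pseudo-axial C14 methyl on C5, giving the equatorial 4β-methyl group cis to C14; isolated alkenes and silyl ethers are inert.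

Step 11
Reactants: 16 8α-(tert-butyldimethylsilyloxy)-9α-(triethylsilyloxy)-4αH,10αH-eremophil-11-en-2-one
Product: 17 8α-(tert-butyldimethylsilyloxy)-9α-hydroxy-4αH,10αH-eremophil-11-en-2-one
Conditions: AcOH/THF/H2O (3:1:1), 25 °C
Reagents that add atoms: none
Why: Acid-catalysed solvolysis removes the more labile triethylsilyl ether selectively in the presence of the tert-butyldimethylsilyl ether, so only the 9α-hydroxyl is freed.

Step 12
Reactants: 17 8α-(tert-butyldimethylsilyloxy)-9α-hydroxy-4αH,10αH-eremophil-11-en-2-one; 18 (E)-3-methylpent-2-enoic acid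
Product: 19 8α-(tert-butyldimethylsilyloxy)-9α-[(E)-3-methylpent-2-enoyloxy]-4αH,10αH-eremophil-11-en-2-one
Conditions: DCC, DMAP (cat.), CH2Cl2, 0 → 25 °C
Reagents that add atoms: none
Why: Steglich esterification is regiospecific because the equatorial 9α-hydroxyl is the only free hydroxyl, and mild carbodiimide activation should keep the E geometry of the β,β-disubstituted enoate.

Step 13
Reactants: 19 8α-(tert-butyldimethylsilyloxy)-9α-[(E)-3-methylpent-2-enoyloxy]-4αH,10αH-eremophil-11-en-2-one
Product: 20 8α-(tert-butyldimethylsilyloxy)-2α-hydroxy-9α-[(E)-3-methylpent-2-enoyloxy]-4αH,10αH-eremophil-11-ene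
Conditions: LiBH(s-Bu)3 (L-Selectride), THF, −78 °C; then H2O
Reagents that add atoms: none
Why: The bulky hydride should attack the unhindered ring-A ketone equatorially, giving the axial 2α-alcohol as with 3-oxo-5α-steroids, and at −78 °C the β,β-disubstituted enoate is not reduced while the silylated O8 prevents acyl migration.

Step 14
Reactants: 20 8α-(tert-butyldimethylsilyloxy)-2α-hydroxy-9α-[(E)-3-methylpent-2-enoyloxy]-4αH,10αH-eremophil-11-ene
Product: 21 2α,8α-dihydroxy-9α-[(E)-3-methylpent-2-enoyloxy]-4αH,10αH-eremophil-11-ene (target)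
Conditions: HF·pyridine, pyridine/THF, 0 → 25 °C
Reagents that add atoms: none
Why: Fluoride-mediated desilylation under buffered, weakly acidic conditions frees the axial 8α-hydroxyl without ester migration or attack on the isopropenyl group.

**Compound list**

1 | (+)-3-carene, (1S,6R)-3,7,7-trimethylbicyclo[4.1.0]hept-3-ene | CC1(C)[C@H]2CC(C)=CC[C@@H]12 | starting material
2 | car-3-en-5-one, (1R,6S)-4,7,7-trimethylbicyclo[4.1.0]hept-3-en-2-one | CC1(C)[C@H]2CC(C)=CC(=O)[C@@H]12 | intermediate
3 | (S)-5-(2-bromopropan-2-yl)-3-methylcyclohex-2-en-1-one | CC(C)(Br)[C@H]1CC(C)=CC(=O)C1 | intermediate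
4 | (S)-3-methyl-5-(prop-1-en-2-yl)cyclohex-2-en-1-one | C=C(C)[C@H]1CC(C)=CC(=O)C1 | intermediate
5 | lithium dienolate of 4 (C8=C9 enolate) | C=C(C)[C@H]1CC(C)=CC(O[Li])=C1 | intermediate
6 | (5R,6R)-6-hydroxy-3-methyl-5-(prop-1-en-2-yl)cyclohex-2-en-1-one (8α-OH, 7β-isopropenyl) | C=C(C)[C@H]1CC(C)=CC(=O)[C@@H]1O | intermediate
7 | (5R,6R)-6-(tert-butyldimethylsilyloxy)-3-methyl-5-(prop-1-en-2-yl)cyclohex-2-en-1-one | C=C(C)[C@H]1CC(C)=CC(=O)[C@@H]1O[Si](C)(C)C(C)(C)C | intermediate
8 | C9 trimethylsilyl enol ether (C9=C10) with 5β-methyl, 5α-vinyl, 7β-isopropenyl, 8α-OSiMe2t-Bu | C=C(C)[C@H]1C[C@](C)(C=C)C=C(O[Si](C)(C)C)[C@@H]1O[Si](C)(C)C(C)(C)C | intermediate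
9 | lithium enolate corresponding to 8 | C=C(C)[C@H]1C[C@](C)(C=C)C=C(O[Li])[C@@H]1O[Si](C)(C)C(C)(C)C | intermediate
10 | (2R,3R,5R,6R)-2-allyl-6-(tert-butyldimethylsilyloxy)-3-methyl-5-(prop-1-en-2-yl)-3-vinylcyclohexan-1-one (10β-allyl, 5β-methyl, 5α-vinyl) | C=C(C)[C@H]1C[C@](C)(C=C)[C@@H](CC=C)C(=O)[C@@H]1O[Si](C)(C)C(C)(C)C | intermediate
11 | (1S,2R,3R,5R,6R)-2-allyl-6-(tert-butyldimethylsilyloxy)-3-methyl-5-(prop-1-en-2-yl)-3-vinylcyclohexan-1-ol (9α-OH) | C=C(C)[C@H]1C[C@](C)(C=C)[C@@H](CC=C)[C@H](O)[C@@H]1O[Si](C)(C)C(C)(C)C | intermediate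
12 | 9-O-triethylsilyl ether of 11 | C=C(C)[C@H]1C[C@](C)(C=C)[C@@H](CC=C)[C@H](O[Si](CC)(CC)CC)[C@@H]1O[Si](C)(C)C(C)(C)C | intermediate
13 | methyl ketone: 10β-(2-oxopropyl), 5β-methyl, 5α-vinyl, 7β-isopropenyl, 8α-OSiMe2t-Bu, 9α-OSiEt3 | C=C(C)[C@H]1C[C@](C)(C=C)[C@@H](CC(C)=O)[C@H](O[Si](CC)(CC)CC)[C@@H]1O[Si](C)(C)C(C)(C)C | intermediate
14 | trimethylsilyl enol ether of 13 (C2=C3) | C=C(C)[C@H]1C[C@](C)(C=C)[C@@H](CC(=C)O[Si](C)(C)C)[C@H](O[Si](CC)(CC)CC)[C@@H]1O[Si](C)(C)C(C)(C)C | intermediate
15 | 8α-(tert-butyldimethylsilyloxy)-9α-(triethylsilyloxy)-10αH-eremophila-3,11-dien-2-one | C=C(C)[C@H]1C[C@]2(C)C(C)=CC(=O)C[C@H]2[C@H](O[Si](CC)(CC)CC)[C@@H]1O[Si](C)(C)C(C)(C)C | intermediate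
16 | 8α-(tert-butyldimethylsilyloxy)-9α-(triethylsilyloxy)-4αH,10αH-eremophil-11-en-2-one | C=C(C)[C@H]1C[C@]2(C)[C@@H](C)CC(=O)C[C@H]2[C@H](O[Si](CC)(CC)CC)[C@@H]1O[Si](C)(C)C(C)(C)C | intermediate
17 | 8α-(tert-butyldimethylsilyloxy)-9α-hydroxy-4αH,10αH-eremophil-11-en-2-one | C=C(C)[C@H]1C[C@]2(C)[C@@H](C)CC(=O)C[C@H]2[C@H](O)[C@@H]1O[Si](C)(C)C(C)(C)C | intermediate
18 | (E)-3-methylpent-2-enoic acid | CC/C(C)=C/C(=O)O | starting material
19 | 8α-(tert-butyldimethylsilyloxy)-9α-[(E)-3-methylpent-2-enoyloxy]-4αH,10αH-eremophil-11-en-2-one | C=C(C)[C@H]1C[C@]2(C)[C@@H](C)CC(=O)C[C@H]2[C@H](OC(=O)/C=C(\C)CC)[C@@H]1O[Si](C)(C)C(C)(C)C | intermediate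
20 | 8α-(tert-butyldimethylsilyloxy)-2α-hydroxy-9α-[(E)-3-methylpent-2-enoyloxy]-4αH,10αH-eremophil-11-ene | C=C(C)[C@H]1C[C@]2(C)[C@@H](C)C[C@H](O)C[C@H]2[C@H](OC(=O)/C=C(\C)CC)[C@@H]1O[Si](C)(C)C(C)(C)C | intermediate
21 | 2α,8α-dihydroxy-9α-[(E)-3-methylpent-2-enoyloxy]-4αH,10αH-eremophil-11-ene | C=C(C)[C@H]1C[C@]2(C)[C@@H](C)C[C@H](O)C[C@H]2[C@H](OC(=O)/C=C(\C)CC)[C@@H]1O | target

**Step count and risks**

Total step count: 14. Longest linear sequence: 14 steps (1 to 21); 18 is used as bought.

Steps most likely to fail: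

- **Step 9.** Insertion of the hindered vinyl group next to the quaternary C5 may be slower than loss of the silyl group from the enol ether, or may occur at the terminal carbon (7-endo). Fallback: from 13, the remaining C5 vinyl group would be oxidised under forcing Tsuji–Wacker conditions (PdCl2, CuCl, O2, DMF/H2O, 60 °C) to the C2,C4-diketone F2. Pyrrolidine/AcOH in toluene at 80 °C would then form the enamine at the unhindered C2 ketone only, so that C3 attacks the C4 acetyl group; aldol condensation returns to 15.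
- **Step 2.** The elimination may remove the ring hydrogen instead of a methyl hydrogen (isopropylidene isomer, then tautomerisation to a phenol), or the enolate may re-close the cyclopropane. Fallback: from 2, hydrative opening with dilute H2SO4 in aqueous THF would give the tertiary alcohol (S)-5-(2-hydroxypropan-2-yl)-3-methylcyclohex-2-en-1-one F1. Dehydration with the Burgess reagent, a syn elimination through a cyclic transition state with neither carbocation nor enolate, would return to 4.
- **Step 5.** The regiospecific enolate may be lost by proton transfer, O-allylation may compete, or the silyl group may migrate from O8 to the enolate oxygen. Fallback: from 8, palladium-catalysed allylation of the silyl enol ether itself with allyl methyl carbonate (Pd2(dba)3, dppe, THF; zerovalent palladium, π-allyl chemistry) would deliver the allyl group to C10 without a free lithium enolate and return to 10. This fallback makes no new compound (F0).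

Further compounds
F0 | step 5 | none | none
F1 | step 2 | (S)-5-(2-hydroxypropan-2-yl)-3-methylcyclohex-2-en-1-one | CC(C)(O)[C@H]1CC(C)=CC(=O)C1
F2 | step 9 | C2,C4-diketone: 10β-(2-oxopropyl), 5α-acetyl, 5β-methyl, 7β-isopropenyl, 8α-OSiMe2t-Bu, 9α-OSiEt3 | C=C(C)[C@H]1C[C@](C)(C(C)=O)[C@@H](CC(C)=O)[C@H](O[Si](CC)(CC)CC)[C@@H]1O[Si](C)(C)C(C)(C)C
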